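**Plan**
- Cuts: in each half, ring B is opened at C9–C10 and at C5–C6. This leaves the (3R,6R)-2,5-dimethoxy-3,6-diaryl-1,4-dioxane 7 and two molecules of the ring-A allylsilane 11. Compound 7 is cut at its two acetal C–O bonds into two molecules of the (R)-α-hydroxy acetal 6.
- Enabling feature: the dioxane joins C7–O–C6′ and C7′–O–C6, so it is the head-to-tail cyclic dimer of an α-hydroxy aldehyde. C6/C6′ are therefore acetal-level carbons next to the benzylic C7/C7′, and C9 is a free arene CH ortho to C8 and para to the isopropyl group. The unit C6(+)–C7–C8=C9 can thus take up the C5=C10 unit of ring A in a formal [4+2] sense.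
- Forward order: ring C is bought (2-isopropylanisole); the dioxane ring is made by cyclodimerisation (step 4); ring A comes from 3-methylcyclohexenone (steps 5, 6). The two B rings are closed last, one after the other in one flask (step 7: C5–C6 by acetal allylation, then C9–C10 by cation–arene closure).
- Stereochemistry: C7/C7′ come from asymmetric transfer hydrogenation (step 3). In step 7, C6/C6′ follow from addition anti to the aryl groups, C5/C5′ from the antiperiplanar SE2′ transition state, and C10/C10′ from equatorial arene attack (trans A/B fusion).

Key step: step 7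

Remark: with homochiral halves and two trans B/dioxane fusions the dioxane of the target cannot be a chair (it is a twist form), so the target is treated as a kinetic product, the C7–O bonds are never allowed to equilibrate, and the two B rings, equivalent by C2 symmetry, are closed in the same operation.

**Route**

Step 1
Reactants: 1 2-isopropylanisole
Product: 2 4-bromo-2-isopropylanisole
Conditions: NBS, MeCN, 0 °C → rt
Reagents that add atoms: N-bromosuccinimide, O=C1CCC(=O)N1Br
Why: Electrophilic aromatic bromination, in which the methoxy group directs to its unhindered para position, so bromine should enter at the carbon that becomes C8.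

Step 2
Reactants: 2 4-bromo-2-isopropylanisole; 3 methyl 2,2-dimethoxyacetate
Product: 5 2,2-dimethoxy-1-[4-methoxy-3-(propan-2-yl)phenyl]ethan-1-one, via arylmagnesium bromide 4 (not isolated)
Conditions: Mg, THF, 40 °C; then added to 3, THF, −78 °C; H2O quench
Reagents that add atoms: none
Why: Grignard formation and acylation by an α,α-dialkoxy ester, where the chelated tetrahedral magnesium alkoxide should persist at −78 °C under inverse addition so that the reaction stops at the ketone.

Step 3
Reactants: 5 2,2-dimethoxy-1-[4-methoxy-3-(propan-2-yl)phenyl]ethan-1-one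
Product: 6 (1R)-2,2-dimethoxy-1-[4-methoxy-3-(propan-2-yl)phenyl]ethan-1-ol
Conditions: RuCl[(S,S)-TsDPEN](p-cymene) (1 mol %), HCO2H/Et3N 5:2, rt
Reagents that add atoms: none
Why: Noyori asymmetric transfer hydrogenation of an aryl ketone, where the (S,S) ligand should deliver hydride in the same spatial sense as for acetophenone and so set C7 as R (the descriptor differs only because CH(OMe)2 outranks aryl).

Step 4
Reactants: 6 (1R)-2,2-dimethoxy-1-[4-methoxy-3-(propan-2-yl)phenyl]ethan-1-ol (two molecules)
Product: 7 (3R,6R)-2,5-dimethoxy-3,6-bis[4-methoxy-3-(propan-2-yl)phenyl]-1,4-dioxane (mixture of anomers at C2/C5)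
Conditions: PPTS (10 mol %), toluene, 5 Å MS, rt → 40 °C
Reagents that add atoms: none
Why: Acid-catalysed transacetalisation in which the carbinol oxygen of each molecule displaces methanol from the acetal of the other (the head-to-tail cyclodimerisation typical of α-hydroxy aldehydes and their acetals), driven by methanol uptake on the sieves and leaving the C7 stereocentres untouched.

Step 5
Reactants: 8 3-methylcyclohex-2-en-1-one
Product: 10 3,3-dimethylcyclohex-1-en-1-yl trifluoromethanesulfonate, via bromomagnesium enolate 9 (not isolated)
Conditions: MeMgBr, CuI (10 mol %), THF, −20 °C; then PhNTf2, DMPU, 0 °C → rt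
Reagents that add atoms: methylmagnesium bromide, C[Mg]Br; N-phenylbis(trifluoromethanesulfonimide), O=S(=O)(N(c1ccccc1)S(=O)(=O)C(F)(F)F)C(F)(F)F
Why: Copper-catalysed conjugate addition builds the gem-dimethyl carbon (C4) and gives the regiodefined enolate, which is trapped on oxygen as the enol triflate (conjugate addition/enolate trapping).

Step 6
Reactants: 10 3,3-dimethylcyclohex-1-en-1-yl trifluoromethanesulfonate
Product: 11 [(3,3-dimethylcyclohex-1-en-1-yl)methyl]trimethylsilane
Conditions: Me3SiCH2MgCl, Pd(PPh3)4 (5 mol %), THF, 0 °C → rt
Reagents that add atoms: (trimethylsilyl)methylmagnesium chloride, C[Si](C)(C)C[Mg]Cl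
Why: Kumada–Corriu cross-coupling of an enol triflate with the silylmethyl Grignard reagent under zerovalent palladium catalysis, the standard route to allylsilanes, with no stereocentre formed.

Step 7
Reactants: 7 (3R,6R)-2,5-dimethoxy-3,6-bis[4-methoxy-3-(propan-2-yl)phenyl]-1,4-dioxane; 11 [(3,3-dimethylcyclohex-1-en-1-yl)methyl]trimethylsilane (2.4 equiv)
Product: 13 target, the C2-symmetric head-to-tail dioxane dimer of 12-methoxyabieta-8,11,13-triene-6α,7β-diol (5S,6R,7R,10S in each half), via bis(methylidenecyclohexyl)dioxane 12 (not isolated)
Conditions: TMSOTf (0.5 equiv), CH2Cl2, −78 → −40 °C; then TfOH (0.5 equiv), −78 → −40 °C; Et3N quench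
Reagents that add atoms: none
Why: TMSOTf ionises each anomeric methoxy group of 7 to a dioxanyl oxocarbenium ion at C6, which is attacked by the γ-carbon (C5) of 11 with loss of the silyl group (Hosomi–Sakurai allylation of a cyclic acetal, as in anomeric C-allylation) to give 12; TfOH then protonates each exocyclic C10=CH2 to the tertiary C10 cation, which alkylates C9 (Friedel–Crafts cycloalkylation, the classical B-ring closure of abietanes), so that the two stages add up to a formal [4+2] annulation of C6–C7–C8=C9 with C5=C10. Each ring B closes as a six-membered, chair-like cation–arene cyclisation (6-endo with respect to the arene C8=C9 bond), and the second of the two closures is the last ring-forming event. C6 and C6′ are controlled by C7/C7′: the two aryl groups are cis on the dioxane, the reactive half-chair carries the neighbouring aryl pseudoaxial, and axial attack anti to it (the face that is also free of the 1,3-related aryl) gives the 6,7-trans arrangement. C5 is controlled by the open antiperiplanar SE2′ transition state in which the quaternary C4 lies anti to C7 and C10 sits beside H6, and C10 by attack of C9 on the equatorial face of the cyclohexyl cation, the axial face being blocked by the axial methyl on C4, which gives the trans A/B fusion with an axial C10 methyl. The step needs C9 and not C14 to be alkylated, which the isopropyl group secures (it flanks C14 and is para to C9), and it needs the acid-labile p-methoxybenzylic C7–O bonds to survive, for which the acid stage is kept at or below −40 °C and is quenched cold with Et3N.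

**Compound list**

1 | 2-isopropylanisole [1-methoxy-2-(propan-2-yl)benzene] | COc1ccccc1C(C)C | starting material
2 | 4-bromo-2-isopropylanisole [4-bromo-1-methoxy-2-(propan-2-yl)benzene] | COc1ccc(Br)cc1C(C)C | intermediate
3 | methyl 2,2-dimethoxyacetate | COC(OC)C(=O)OC | starting material
4 | [4-methoxy-3-(propan-2-yl)phenyl]magnesium bromide (formed in the flask, not isolated) | COc1ccc([Mg]Br)cc1C(C)C | intermediate
5 | 2,2-dimethoxy-1-[4-methoxy-3-(propan-2-yl)phenyl]ethan-1-one | COc1ccc(cc1C(C)C)C(=O)C(OC)OC | intermediate
6 | (1R)-2,2-dimethoxy-1-[4-methoxy-3-(propan-2-yl)phenyl]ethan-1-ol | COc1ccc(cc1C(C)C)[C@@H](O)C(OC)OC | intermediate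
7 | (3R,6R)-2,5-dimethoxy-3,6-bis[4-methoxy-3-(propan-2-yl)phenyl]-1,4-dioxane, aryl groups cis, anomeric carbons C2/C5 as a mixture | COc1ccc(cc1C(C)C)[C@H]1OC(OC)[C@H](OC1OC)c1ccc(OC)c(C(C)C)c1 | intermediate
8 | 3-methylcyclohex-2-en-1-one | CC1=CC(=O)CCC1 | starting material
9 | bromomagnesium 3,3-dimethylcyclohex-1-en-1-olate (formed in the flask, not isolated) | CC1(C)CCCC(O[Mg]Br)=C1 | intermediate
10 | 3,3-dimethylcyclohex-1-en-1-yl trifluoromethanesulfonate | CC1(C)CCCC(OS(=O)(=O)C(F)(F)F)=C1 | intermediate
11 | [(3,3-dimethylcyclohex-1-en-1-yl)methyl]trimethylsilane | C[Si](C)(C)CC1=CC(C)(C)CCC1 | intermediate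
12 | (2R,3R,5R,6R)-2,5-bis[(1S)-2,2-dimethyl-6-methylidenecyclohexyl]-3,6-bis[4-methoxy-3-(propan-2-yl)phenyl]-1,4-dioxane; each cyclohexyl trans to the neighbouring aryl (formed in the flask, not isolated) | COc1ccc(cc1C(C)C)[C@H]1O[C@H]([C@@H]2C(=C)CCCC2(C)C)[C@H](O[C@@H]1[C@@H]1C(=C)CCCC1(C)C)c1ccc(OC)c(C(C)C)c1 | intermediate
13 | target: two 12-methoxyabieta-8,11,13-triene units (5S,10S, trans A/B) joined by a 1,4-dioxane through 6α-O–C7′ and 6′α-O–C7 ether links, with H6 β and H7 α (5S,6R,7R,10S in each half) | COc1cc2c(cc1C(C)C)[C@H]1O[C@H]3[C@H](O[C@@H]1[C@H]1C(C)(C)CCC[C@]21C)c1cc(C(C)C)c(OC)cc1[C@@]1(C)CCCC(C)(C)[C@H]31 | target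

**Step count**

Total steps: 7. Longest linear sequence: 5 (steps 1, 2, 3, 4, 7).

**Steps most likely to fail**

1. Step 7.
   - What may go wrong: loss of the C7 proton from the oxocarbenium ion (enol ether formation) and re-protonation, which would erode the C7 configuration.
   - What may go wrong: endocyclic instead of exocyclic acetal cleavage.
   - What may go wrong: in the TfOH stage, ionisation of a benzylic C7–O bond with reclosure to a cis-fused isomer, or ipso attack at C8.
   - Fallback: this replaces the Brønsted-acid cation cascade by a separate radical–polar crossover closure under near-neutral conditions. The TMSOTf stage is quenched with Et3N and 12 is isolated (no new compound, F0). Setting out from 12, both B rings should close by cobalt-catalysed hydrogen-atom-transfer hydroarylation of the 1,1-disubstituted alkenes. The conditions are [N,N′-bis(3,5-di-tert-butylsalicylidene)-1,2-cyclohexanediaminato]cobalt (a divalent cobalt salen complex), N-fluoro-2,4,6-trimethylpyridinium tetrafluoroborate, 1,1,3,3-tetramethyldisiloxane, PhCF3, rt. This known intramolecular alkene hydroarylation needs no strong acid and should obey the same equatorial-attack preference at C10. The route is rejoined at 13.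

2. Step 4.
   - What may go wrong: incomplete cyclodimerisation with build-up of open-chain oligomers, because the homochiral dimer must carry one aryl group axial.
   - What may go wrong: epimerisation at C7 through the enol ether under prolonged acid, which would drain material into the more stable heterochiral dimer.
   - Fallback: this uses spontaneous lactol dimerisation in place of acid-driven transacetalisation. Setting out from 6, mild aqueous hydrolysis (Amberlyst-15, acetone/H2O, rt) should free (2R)-2-hydroxy-2-[4-methoxy-3-(propan-2-yl)phenyl]acetaldehyde F1. On concentration this should dimerise, as α-hydroxy aldehydes do, to the (3R,6R)-3,6-diaryl-1,4-dioxane-2,5-diol F2. Acetylation (Ac2O, pyridine, DMAP, 0 °C) should give the 2,5-diyl diacetate F3, whose anomeric acetates leave more readily and favour exocyclic cleavage. F3 takes the place of 7 under the step-7 conditions, and the route is rejoined at 12.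

3. Step 2.
   - What may go wrong: over-addition of 4 to ketone 5 if the tetrahedral intermediate collapses before the quench.
   - Fallback: this uses electrophilic acylation in place of the organometallic route. Setting out from 1, Friedel–Crafts acylation with dichloroacetyl chloride and AlCl3 (CH2Cl2, 0 °C) should go para to the methoxy group and give 2,2-dichloro-1-[4-methoxy-3-(propan-2-yl)phenyl]ethan-1-one F4. NaOMe in MeOH (0 °C → rt) should then convert the CHCl2 group into the dimethyl acetal, and the route is rejoined at 5.

**Further compounds**

F0 | step 7 | none | none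
F1 | step 4 | (2R)-2-hydroxy-2-[4-methoxy-3-(propan-2-yl)phenyl]acetaldehyde | COc1ccc(cc1C(C)C)[C@@H](O)C=O
F2 | step 4 | (3R,6R)-3,6-bis[4-methoxy-3-(propan-2-yl)phenyl]-1,4-dioxane-2,5-diol (mixture of anomers) | COc1ccc(cc1C(C)C)[C@H]1OC(O)[C@H](OC1O)c1ccc(OC)c(C(C)C)c1
F3 | step 4 | (3R,6R)-3,6-bis[4-methoxy-3-(propan-2-yl)phenyl]-1,4-dioxane-2,5-diyl diacetate (mixture of anomers) | COc1ccc(cc1C(C)C)[C@H]1OC(OC(C)=O)[C@H](OC1OC(C)=O)c1ccc(OC)c(C(C)C)c1
F4 | step 2 | 2,2-dichloro-1-[4-methoxy-3-(propan-2-yl)phenyl]ethan-1-one | COc1ccc(cc1C(C)C)C(=O)C(Cl)Cl
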